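**Strategy.** Everything rests on ring D, the cyclopentanone C8–C14–C13–C16–C15 of the bicyclo[3.2.1]octane (ent-kaurane numbering). C8–C14 lies α,β to the lactone carbonyl C7, so an α-methylene lactone is its latent 1,2-dianion; C13(OH)–C16–C15(=O) is a 1,3-dielectrophile, a β-keto imide. One SmI2 reduction therefore closes ring C (C13–C14, ketyl–olefin addition) and ring D (C8–C15, enolate acylation) in a single operation and sets C13 and the quaternary C8. The precursor holds only ring A and the spiro-lactone ring B, with the β-keto imide chain on C9; it comes from a ring A α-formyl ketone, a Morita–Baylis–Hillman carbonate and an Evans aldol.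

Key step: step 16

Numbering used throughout (ent-kaurane): ring A = C1–C5, C10; lactone ring B = C7, C8, C9, C10, C20, O; ring C = C8, C9, C11–C14; ring D = C8, C14, C13, C16, C15; C6 = CH2OH on C5; C17 = methyl on C16.

Assumption: (R)-BINAP (step 2) is taken to give the sense of induction drawn; the mirror-image ligand would be used otherwise. The C1 carbinol of step 11 is drawn as the expected 1S epimer; this centre is erased in step 18.

**Step 1**
Reactants: 1 4,4-dimethylcyclohex-2-en-1-one
Product: 2 4,4-dimethylcyclohexa-2,5-dien-1-one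
Conditions: DDQ, p-TsOH (cat.), 1,4-dioxane, reflux
Reagents that add atoms: none
Why: DDQ dehydrogenation of a ketone through its enol; only C5–C6 can be desaturated and the quaternary C4 blocks aromatisation, so the cross-conjugated dienone should form cleanly.

**Step 2**
Reactants: 2 4,4-dimethylcyclohexa-2,5-dien-1-one
Product: 3 (5R)-5-ethenyl-4,4-dimethylcyclohex-2-en-1-one
Conditions: CH2=CHBF3K (1.0 equiv), 2 (1.3 equiv), [Rh(cod)2]BF4 (3 mol %), (R)-BINAP (3.3 mol %), toluene/H2O 10:1, 100 °C
Reagents that add atoms: potassium vinyltrifluoroborate, [K+].C=C[B-](F)(F)F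
Why: Hayashi–Miyaura rhodium-catalysed asymmetric 1,4-addition desymmetrises the dienone, the ligand choosing the enantioface of one enone and so setting C5, and the product keeps the ring A enone with C10 as its only enolisable position.

**Step 3**
Reactants: 3 (5R)-5-ethenyl-4,4-dimethylcyclohex-2-en-1-one
Product: 5 (5S)-5-(hydroxymethyl)-4,4-dimethylcyclohex-2-en-1-one, via keto-aldehyde 4 (not isolated)
Conditions: O3, CH2Cl2/MeOH, −78 °C (Sudan Red 7B end point); Me2S; then NaBH4 (0.5 equiv), EtOH, −78 °C
Reagents that add atoms: ozone, [O-][O+]=O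
Why: Ozonolysis is chemoselective for the isolated vinyl group over the electron-poor enone, and NaBH4 at −78 °C reduces the aldehyde much faster than the conjugated ketone; cold, neutral conditions keep C5 (α to the aldehyde in 4) from epimerising.

**Step 4**
Reactants: 5 (5S)-5-(hydroxymethyl)-4,4-dimethylcyclohex-2-en-1-one
Product: 6 (5S)-5-{[tert-butyl(dimethyl)silyl]oxymethyl}-4,4-dimethylcyclohex-2-en-1-one
Conditions: TBSCl, imidazole, DMF, 23 °C
Reagents that add atoms: tert-butyldimethylsilyl chloride, CC(C)(C)[Si](C)(C)Cl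
Why: Standard silyl ether protection of the primary alcohol (C6–OH), needed before the enolate chemistry at C10.

**Step 5**
Reactants: 6 (5S)-5-{[tert-butyl(dimethyl)silyl]oxymethyl}-4,4-dimethylcyclohex-2-en-1-one
Product: 7 (5R,6Z)-5-{[tert-butyl(dimethyl)silyl]oxymethyl}-6-(hydroxymethylidene)-4,4-dimethylcyclohex-2-en-1-one
Conditions: NaH, HCO2Et, EtOH (cat.), THF, 0 → 23 °C; aq. NH4Cl
Reagents that add atoms: ethyl formate, CCOC=O
Why: Claisen formylation; C10 is the only enolisable position (C2 is vinylic, C4 quaternary), and the product, a hydrogen-bonded Z-enol, is the 1,3-dicarbonyl C–H acid needed in step 9 and already carries C20.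

**Step 6**
Reactants: 8 methyl 4,4-dimethoxybutanoate
Product: 9 4,4-dimethoxybutanal
Conditions: i-Bu2AlH (1.05 equiv), CH2Cl2, −78 °C; aq. KNaC4H4O6 (potassium sodium tartrate)
Reagents that add atoms: none
Why: Partial ester reduction; the aluminium hemiacetal is stable at −78 °C and releases the aldehyde only on work-up, and the acetal is inert.

**Step 7**
Reactants: 9 4,4-dimethoxybutanal; 10 methyl acrylate
Product: 11 methyl 3-hydroxy-6,6-dimethoxy-2-methylidenehexanoate (racemic)
Conditions: DABCO (0.5 equiv), methyl acrylate (3 equiv), MeOH, 23 °C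
Reagents that add atoms: none
Why: Morita–Baylis–Hillman reaction; the racemic carbinol centre is immaterial because it is lost in step 9.

**Step 8**
Reactants: 11 methyl 3-hydroxy-6,6-dimethoxy-2-methylidenehexanoate
Product: 12 methyl 3-[(tert-butoxycarbonyl)oxy]-6,6-dimethoxy-2-methylidenehexanoate (racemic)
Conditions: Boc2O, DMAP (cat.), CH2Cl2, 0 → 23 °C
Reagents that add atoms: di-tert-butyl dicarbonate, CC(C)(C)OC(=O)OC(=O)OC(C)(C)C
Why: DMAP-catalysed O-acylation turns the allylic alcohol into the carbonate leaving group required for Lewis-base allylic alkylation.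

**Step 9**
Reactants: 7 hydroxymethylidene ketone; 12 Morita–Baylis–Hillman carbonate
Product: 13 methyl (3S)-3-[(1S,6R)-6-{[tert-butyl(dimethyl)silyl]oxymethyl}-1-formyl-5,5-dimethyl-2-oxocyclohex-3-en-1-yl]-6,6-dimethoxy-2-methylidenehexanoate
Conditions: (DHQD)2PHAL or (DHQ)2PHAL (10 mol %, the single pseudo-enantiomer that gives 13), 12 (1.3 equiv), toluene, 25 → 40 °C
Reagents that add atoms: none
Why: Lewis-base-catalysed asymmetric allylic alkylation of a Morita–Baylis–Hillman carbonate (SN2′–SN2′): the quinuclidine nitrogen displaces the carbonate, the released tert-butoxide deprotonates 7, and the enolate carbon C10 attacks the allylammonium ion at C9 on the ring A face anti to the C5 CH2OTBS group and away from the syn-axial C4 methyl (sets C10, C20 cis to C6), while the chiral ammonium shields one face of C9 (sets C9); the C8=C14 methylene and the C7 ester arrive in the same step.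

**Step 10**
Reactants: 13 quaternary aldehyde
Product: 15 (5S,6S,11R)-11-{[tert-butyl(dimethyl)silyl]oxymethyl}-5-(3,3-dimethoxypropyl)-10,10-dimethyl-4-methylidene-2-oxaspiro[5.5]undec-8-ene-3,7-dione, via hydroxy ester 14 (not isolated)
Conditions: NaBH4, THF/MeOH, −78 °C; then PPTS (cat.), CH2Cl2, 23 °C
Reagents that add atoms: none
Why: Chemoselective carbonyl reduction followed by lactonisation: NaBH4 at −78 °C reduces the β-keto aldehyde far faster than the hindered enone or the acrylate, and the C20 alcohol closes the six-membered lactone on the C7 ester (6-exo-trig, helped by the quaternary C10) while C1 is still a ketone, so only the 7,20-lactone can form.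

**Step 11**
Reactants: 15 spirolactone enone
Product: 16 (5S,6S,7S,11R)-11-{[tert-butyl(dimethyl)silyl]oxymethyl}-5-(3,3-dimethoxypropyl)-7-hydroxy-10,10-dimethyl-4-methylidene-2-oxaspiro[5.5]undec-8-en-3-one
Conditions: NaBH4, CeCl3·7H2O, MeOH, −78 °C
Reagents that add atoms: none
Why: Luche 1,2-reduction masks the ring A enone (incompatible with SmI2) without touching the α-methylene lactone; hydride is expected anti to the axial C20, giving the 1S alcohol, a centre that is oxidised again in step 18.

**Step 12**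
Reactants: 16 allylic alcohol
Product: 17 (5S,6S,7S,11R)-7-{[tert-butyl(dimethyl)silyl]oxy}-11-{[tert-butyl(dimethyl)silyl]oxymethyl}-5-(3,3-dimethoxypropyl)-10,10-dimethyl-4-methylidene-2-oxaspiro[5.5]undec-8-en-3-one
Conditions: TBSOTf, 2,6-lutidine, CH2Cl2, −78 → −40 °C
Reagents that add atoms: tert-butyldimethylsilyl triflate, CC(C)(C)[Si](C)(C)OS(=O)(=O)C(F)(F)F
Why: Silyl triflate silylation of the hindered allylic alcohol; the low temperature keeps the dimethyl acetal intact.

**Step 13**
Reactants: 17 bis-silyl ether acetal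
Product: 18 3-[(5S,6S,7S,11R)-7-{[tert-butyl(dimethyl)silyl]oxy}-11-{[tert-butyl(dimethyl)silyl]oxymethyl}-10,10-dimethyl-4-methylidene-3-oxo-2-oxaspiro[5.5]undec-8-en-5-yl]propanal
Conditions: LiBF4, MeCN/H2O 98:2, 23 °C
Reagents that add atoms: water, O
Why: Mild Lewis-acid acetal hydrolysis unmasks the C13 aldehyde and should leave both silyl ethers and the α-methylene lactone untouched.

**Step 14**
Reactants: 18 aldehyde; 19 (4R)-4-benzyl-3-propanoyl-1,3-oxazolidin-2-one
Product: 20 Evans syn-aldol adduct, the (2R,3S)-3-hydroxy-2-methyl imide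
Conditions: 19, Bu2BOTf, i-Pr2NEt, CH2Cl2, −78 → 0 °C; then 18, −78 → 0 °C; pH 7 phosphate buffer, MeOH, H2O2, 0 °C
Reagents that add atoms: none
Why: Evans syn-aldol: the Z-boron enolate reacts through a Zimmerman–Traxler chair under auxiliary control, which sets C16 (R) (and a transient 13S carbinol) and forms the C13–C16 bond.

**Step 15**
Reactants: 20 aldol adduct
Product: 21 β-keto imide, the (2R)-2-methyl-3-oxo imide
Conditions: SO3·pyridine, DMSO, i-Pr2NEt, CH2Cl2, −15 → 0 °C
Reagents that add atoms: none
Why: Parikh–Doering oxidation; the α-methyl β-keto imide resists enolisation (allylic strain in its enol), so C16 keeps its configuration.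

**Step 16**
Reactants: 21 β-keto imide
Product: 23 1-O,6-O-bis(tert-butyldimethylsilyl) ether of carbinol 24 (rings A–D complete), via samarium enolate 22 (not isolated)
Conditions: SmI2 (2.2 equiv, 0.1 M in THF), THF, −78 °C, slow addition of 21; then −78 → −20 °C; sat. aq. NH4Cl
Reagents that add atoms: none
Why: SmI2 reduces the chelating β-keto imide ketone to a trivalent-samarium ketyl that adds 6-endo-trig to C14 of the α-methylene lactone (C13–C14, ring C); a second electron gives the lactone enolate 22, whose C8 attacks the imide carbonyl C15 in a 5-(enolexo)-exo-trig Dieckmann-type acylation that expels the oxazolidinone (C8–C15, ring D). The closest known reaction type is the SmI2 ketyl–olefin cyclisation/enolate-trapping cascade (radical–polar crossover), here ended by intramolecular acylation in place of an aldol. C13 is set in a chair-like transition state in which the lactone holds C10 pseudo-equatorial, the samarium-bound ketyl oxygen is axial and bridged to the s-cis lactone carbonyl oxygen, and the branched C16 chain is equatorial, which puts the hydroxyl cis to C10. C8 follows from C13, because the acyl chain can only bridge C13 and C8 in a cis-1,3 sense, and C16 is carried through unchanged since the β-keto imide does not enolise. The step needs ketyl formation at the β-keto imide and not at the lactone (secured by chelation), 6-endo over 5-exo addition (attack at the unsubstituted terminus gives the ester-stabilised tertiary radical) and acylation before protonation (aprotic medium, slow addition, activated imide acyl donor).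

**Step 17**
Reactants: 23 bis-silyl ether
Product: 24 (1S)-carbinol of the target (C1 allylic alcohol, free C6 and C13 hydroxyls)
Conditions: HF·pyridine, pyridine, THF, 0 → 40 °C
Reagents that add atoms: none
Why: Fluoride desilylation under mildly acidic conditions removes both silyl ethers and spares the β-hydroxy ketone (no retro-aldol) and the epimerisable C16.

**Step 18**
Reactants: 24 triol
Product: 25 target (CNP0533761.1)
Conditions: activated MnO2 (excess), CH2Cl2, 23 °C
Reagents that add atoms: none
Why: MnO2 allylic oxidation converts only the C1 allylic alcohol (not the primary C6 or tertiary C13 hydroxyl) into the ring A enone under neutral conditions, so C16 is not epimerised.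

**Compound list**

1 | 4,4-dimethylcyclohex-2-en-1-one | CC1(C)CCC(=O)C=C1 | starting material
2 | 4,4-dimethylcyclohexa-2,5-dien-1-one | CC1(C)C=CC(=O)C=C1 | intermediate
3 | (5R)-5-ethenyl-4,4-dimethylcyclohex-2-en-1-one | C=C[C@H]1CC(=O)C=CC1(C)C | intermediate
4 | (1S)-2,2-dimethyl-5-oxocyclohex-3-ene-1-carbaldehyde | O=C[C@H]1CC(=O)C=CC1(C)C | intermediate
5 | (5S)-5-(hydroxymethyl)-4,4-dimethylcyclohex-2-en-1-one | OC[C@H]1CC(=O)C=CC1(C)C | intermediate
6 | (5S)-5-{[tert-butyl(dimethyl)silyl]oxymethyl}-4,4-dimethylcyclohex-2-en-1-one | CC(C)(C)[Si](C)(C)OC[C@H]1CC(=O)C=CC1(C)C | intermediate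
7 | (5R,6Z)-5-{[tert-butyl(dimethyl)silyl]oxymethyl}-6-(hydroxymethylidene)-4,4-dimethylcyclohex-2-en-1-one | CC(C)(C)[Si](C)(C)OC[C@H]1/C(=C/O)C(=O)C=CC1(C)C | intermediate
8 | methyl 4,4-dimethoxybutanoate | COC(=O)CCC(OC)OC | starting material
9 | 4,4-dimethoxybutanal | O=CCCC(OC)OC | intermediate
10 | methyl acrylate | C=CC(=O)OC | starting material
11 | methyl 3-hydroxy-6,6-dimethoxy-2-methylidenehexanoate (racemic) | C=C(C(=O)OC)C(O)CCC(OC)OC | intermediate
12 | methyl 3-[(tert-butoxycarbonyl)oxy]-6,6-dimethoxy-2-methylidenehexanoate (racemic) | C=C(C(=O)OC)C(OC(=O)OC(C)(C)C)CCC(OC)OC | intermediate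
13 | methyl (3S)-3-[(1S,6R)-6-{[tert-butyl(dimethyl)silyl]oxymethyl}-1-formyl-5,5-dimethyl-2-oxocyclohex-3-en-1-yl]-6,6-dimethoxy-2-methylidenehexanoate | COC(OC)CC[C@H](C(=C)C(=O)OC)[C@]1(C=O)C(=O)C=CC(C)(C)[C@H]1CO[Si](C)(C)C(C)(C)C | intermediate
14 | methyl (3S)-3-[(1S,6R)-6-{[tert-butyl(dimethyl)silyl]oxymethyl}-1-(hydroxymethyl)-5,5-dimethyl-2-oxocyclohex-3-en-1-yl]-6,6-dimethoxy-2-methylidenehexanoate | COC(OC)CC[C@H](C(=C)C(=O)OC)[C@]1(CO)C(=O)C=CC(C)(C)[C@H]1CO[Si](C)(C)C(C)(C)C | intermediate
15 | (5S,6S,11R)-11-{[tert-butyl(dimethyl)silyl]oxymethyl}-5-(3,3-dimethoxypropyl)-10,10-dimethyl-4-methylidene-2-oxaspiro[5.5]undec-8-ene-3,7-dione | COC(OC)CC[C@@H]1C(=C)C(=O)OC[C@]12C(=O)C=CC(C)(C)[C@H]2CO[Si](C)(C)C(C)(C)C | intermediate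
16 | (5S,6S,7S,11R)-11-{[tert-butyl(dimethyl)silyl]oxymethyl}-5-(3,3-dimethoxypropyl)-7-hydroxy-10,10-dimethyl-4-methylidene-2-oxaspiro[5.5]undec-8-en-3-one | COC(OC)CC[C@@H]1C(=C)C(=O)OC[C@]12[C@@H](O)C=CC(C)(C)[C@H]2CO[Si](C)(C)C(C)(C)C | intermediate
17 | (5S,6S,7S,11R)-7-{[tert-butyl(dimethyl)silyl]oxy}-11-{[tert-butyl(dimethyl)silyl]oxymethyl}-5-(3,3-dimethoxypropyl)-10,10-dimethyl-4-methylidene-2-oxaspiro[5.5]undec-8-en-3-one | COC(OC)CC[C@@H]1C(=C)C(=O)OC[C@]12[C@@H](O[Si](C)(C)C(C)(C)C)C=CC(C)(C)[C@H]2CO[Si](C)(C)C(C)(C)C | intermediate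
18 | 3-[(5S,6S,7S,11R)-7-{[tert-butyl(dimethyl)silyl]oxy}-11-{[tert-butyl(dimethyl)silyl]oxymethyl}-10,10-dimethyl-4-methylidene-3-oxo-2-oxaspiro[5.5]undec-8-en-5-yl]propanal | O=CCC[C@@H]1C(=C)C(=O)OC[C@]12[C@@H](O[Si](C)(C)C(C)(C)C)C=CC(C)(C)[C@H]2CO[Si](C)(C)C(C)(C)C | intermediate
19 | (4R)-4-benzyl-3-propanoyl-1,3-oxazolidin-2-one | CCC(=O)N1[C@H](Cc2ccccc2)COC1=O | starting material
20 | (4R)-4-benzyl-3-[(2R,3S)-3-hydroxy-2-methyl-5-(Sp)pentanoyl]-1,3-oxazolidin-2-one, Sp = the (5S,6S,7S,11R)-spirolactone-5-yl group of 18 | C[C@H]([C@@H](O)CC[C@@H]1C(=C)C(=O)OC[C@]12[C@@H](O[Si](C)(C)C(C)(C)C)C=CC(C)(C)[C@H]2CO[Si](C)(C)C(C)(C)C)C(=O)N3[C@H](Cc4ccccc4)COC3=O | intermediate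
21 | (4R)-4-benzyl-3-[(2R)-2-methyl-3-oxo-5-(Sp)pentanoyl]-1,3-oxazolidin-2-one, Sp as in 20 | C[C@H](C(=O)CC[C@@H]1C(=C)C(=O)OC[C@]12[C@@H](O[Si](C)(C)C(C)(C)C)C=CC(C)(C)[C@H]2CO[Si](C)(C)C(C)(C)C)C(=O)N3[C@H](Cc4ccccc4)COC3=O | intermediate
22 | trivalent-samarium alkoxide/lactone enolate after ring C closure (C13–O–SmI2, C8=C7–O–SmI2, imide intact) | C[C@H]([C@]1(O[Sm](I)I)CC[C@@H]2C(C1)=C(O[Sm](I)I)OC[C@]23[C@@H](O[Si](C)(C)C(C)(C)C)C=CC(C)(C)[C@H]3CO[Si](C)(C)C(C)(C)C)C(=O)N4[C@H](Cc5ccccc5)COC4=O | intermediate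
23 | 1-O,6-O-bis(tert-butyldimethylsilyl) ether of 24; (1S,5R,8S,9S,10S,13S,16R), rings A–D complete, C15 ketone, C13 hydroxyl | C[C@H]1C(=O)[C@]23C[C@@]1(O)CC[C@H]2[C@]1(COC3=O)[C@@H](O[Si](C)(C)C(C)(C)C)C=CC(C)(C)[C@H]1CO[Si](C)(C)C(C)(C)C | intermediate
24 | (1S)-1-hydroxy analogue of the target (C1 allylic alcohol in place of the C1 ketone) | C[C@H]1C(=O)[C@]23C[C@@]1(O)CC[C@H]2[C@]1(COC3=O)[C@@H](O)C=CC(C)(C)[C@H]1CO | intermediate
25 | CNP0533761.1; (5R,8S,9S,10S,13S,16R) | C[C@H]1C(=O)[C@]23C[C@@]1(O)CC[C@H]2[C@]1(COC3=O)C(=O)C=CC(C)(C)[C@H]1CO | target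

**Count.** Total step count: 18. Longest linear sequence: 15 steps (steps 1–5 and 9–18; steps 6–8 make carbonate 12 in a side branch).

**Steps most likely to fail**

Step 16 (key cascade). The trivalent-samarium enolate may be protonated, or the samarium aldolate may fragment (retro-aldol, or attack of the C13 alkoxide on the carbamate carbonyl), before the acyl transfer, because ring C has to leave its chair to bring C15 over C8. Facial selectivity at C13 may also erode if the samarium bridge to the lactone carbonyl is lost, and excess SmI2 may over-reduce the C15 ketone. Fallback (sets out from 21, comes back at 24): SmI2 with t-BuOH (2 equiv) in THF at −78 °C stops the sequence after the ketyl–olefin cyclisation and should give the ring C hydroxy imide F1 (C8 protonated, either epimer). TMSOTf/2,6-lutidine then caps the tertiary alcohol as the trimethylsilyl ether F2, so that retro-aldol is blocked. LiN(SiMe3)2 in THF (−78 → 0 °C) generates the lactone enolate, which closes ring D by Dieckmann-type acylation to the tris-silyl ether F3. The HF·pyridine treatment of step 17 removes all three silyl groups and gives 24.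

Step 9 (allylic alkylation). The SN2′ attack on a β-alkyl allylammonium ion may be slow, O-allylation may compete with C-allylation, or catalyst control at C9 and substrate control at C10 may be mismatched. Fallback (sets out from 7 and 11, comes back at 13): NBS/Me2S in CH2Cl2 converts 11 with allylic transposition into the (Z)-allylic bromide F4. K2CO3 in acetone O-alkylates 7 to the (E)-allyloxymethylidene ketone F5. Heating F5 (toluene, 140 °C, BHT) triggers a Claisen rearrangement. Its chair transition state, on the ring A face anti to the C5 substituent, places C5 and the C11 chain axial, so it should deliver the same 9S,10S aldehyde 13 under substrate control alone.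

Step 2 (desymmetrising conjugate addition). Enantioface selection may be insufficient, the vinyl donor may protodeboronate, or addition at the hindered β-carbon next to the quaternary C4 may be sluggish or occur twice. Fallback (sets out from 2, comes back at 5): an iminium-catalysed desymmetrising Michael addition of nitromethane (9-amino-9-deoxy-epi-cinchona primary amine of the appropriate pseudo-enantiomeric series, PhCO2H) should give the nitromethyl enone F6. A Nef reaction (NaOMe, then buffered aqueous TiCl3/NH4OAc) converts it into aldehyde 4, which is reduced as in step 3 (NaBH4, −78 °C) to 5.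

**Further compounds**

F1 | step 16 | ring C hydroxy imide (C13 tertiary alcohol, C8–H, imide intact; C8 either epimer) | C[C@H]([C@]1(O)CC[C@@H]2C(C1)C(=O)OC[C@]23[C@@H](O[Si](C)(C)C(C)(C)C)C=CC(C)(C)[C@H]3CO[Si](C)(C)C(C)(C)C)C(=O)N4[C@H](Cc5ccccc5)COC4=O
F2 | step 16 | C13 trimethylsilyl ether of F1 | C[C@H]([C@]1(O[Si](C)(C)C)CC[C@@H]2C(C1)C(=O)OC[C@]23[C@@H](O[Si](C)(C)C(C)(C)C)C=CC(C)(C)[C@H]3CO[Si](C)(C)C(C)(C)C)C(=O)N4[C@H](Cc5ccccc5)COC4=O
F3 | step 16 | C13 trimethylsilyl ether of 23 | C[C@H]1C(=O)[C@]23C[C@@]1(O[Si](C)(C)C)CC[C@H]2[C@]1(COC3=O)[C@@H](O[Si](C)(C)C(C)(C)C)C=CC(C)(C)[C@H]1CO[Si](C)(C)C(C)(C)C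
F4 | step 9 | methyl (2Z)-2-(bromomethyl)-6,6-dimethoxyhex-2-enoate | COC(OC)CC/C=C(\CBr)C(=O)OC
F5 | step 9 | (E)-allyloxymethylidene ketone from O-alkylation of 7 with F4 | CC(C)(C)[Si](C)(C)OC[C@H]1/C(=C\OC/C(C(=O)OC)=C\CCC(OC)OC)C(=O)C=CC1(C)C
F6 | step 2 | (5S)-4,4-dimethyl-5-(nitromethyl)cyclohex-2-en-1-one | [O-][N+](=O)C[C@H]1CC(=O)C=CC1(C)C
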